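(The numbers stand for no real mixture; the flask was simulated.)

If each weak acid released from the substrate is caught at once by another substrate as idle adduct, two substrates leave for every one that reacts.

    weak acid + target → side product (k1 = 1.7 M⁻¹ h⁻¹)
    weak acid ⇌ conjugate base + acid, settled at all times (K2 = 3.2 × 10⁻¹⁰ M)
    weak acid + scavenger → scavenged by-product (k3 = 4.0 M⁻¹ h⁻¹)
    substrate + weak acid ⇌ idle adduct, settled at all times (K4 = 7000 M⁻¹)
    target → over-reaction product (k5 = 0.044 h⁻¹)
    substrate + acid → weak acid + acid + target (k6 = 1500 M⁻¹ h⁻¹)
    substrate → weak acid + target (k7 = 0.0032 h⁻¹)
substrate 39 mM; acid 0.0390 mM; scavenger 46.8 mM; time 20 h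
- acid is the free proton; pH is minus the decimal logarithm of its molar concentration
- amounts and yields of weak acid count idle adduct too
- what has gone from substrate into another species counts as reacted, even if it can come back
- run time (flask): 20 h
1. part of the substrate that has reacted at 20 h
2. pH of the solution at 20 h

The reckoning here begins with the acid. Even the whole charge as weak acid would give about 3.20 × 10⁻⁴ mM of acid, less than the 0.0390 mM charged, so the acid, and with it the pH, stays near its starting value. Release is therefore pseudo-first-order, with constant

r = 0.0617 h⁻¹

Let a be the free substrate and x the released part, as fractions of the charge. At the early end, binding strength times a is 270, far above one. The adduct then holds about x, so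

a = 1 − 2x, and a falls at 2·r·a

At the far end, with that product below one, weak acid stays free and the doubling stops. Joining the ends needs one number, the doubled turnover, 2·r·t, the releases each substrate has had time for, counted twice: 2.47.

a = exp(−N), so the reacted part is 91.5%

Was one number enough? At the end, binding strength times a is still 23.1, above one. The scavenger's half-life on free weak acid, 3.7 h, stretches by that factor to 85.7 h, longer than the run.

The forecast gives 89% and pH 4.41, lower in c than this reckoning, on the same doubling: the adduct “roughly doubles its disappearance rate”.

The flask gives 89.5% and pH 4.41, with 98% of its scavenger still free. At 10.0 h, exp(−N/2) gives 29.1% and the flask holds 29.6% free substrate. A neighbour flask with 0.097 mM of acid has N = 5.95, which gives 99.7% against its 96.6%. That neighbour flask ends with 3.4% of its substrate free, so its binding strength times a comes to 9.28.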